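Assumption: the structural formula of the target fixes the four carbon stereocentres (2R,3R in both halves) but not the sense of the biaryl axis, and the route aims at the (aR) axis of natural theasinensin C; SMILES strings cannot show the axis, so it is carried in the names, the twist being the same from 18 to 27 (only the mono-coupled iodide 19 formally reads (aS), because the sequence-rule priority of the ortho positions changes on one ring alone).

## Analysis of the target

Theasinensin C is a C2-symmetric dimer of two (2R,3R)-flavan-3-ol halves, each a phloroglucinol ring A fused to a dihydropyran (O1, C2, C3, C4, C4a, C8a) with a pyrogallol ring B on C2, and the halves are joined by a bond between C2' of the two B rings. Each half has two stereocentres, C2 (aryl) and C3 (hydroxyl), in the cis arrangement, which is the less stable one for a 2-aryl-chroman-3-ol. Because the halves are identical, there are two stereochemical problems, each solved twice. The biaryl bond has four ortho substituents (C1' and the C3' oxygen on each ring) and is a stable stereogenic axis; the other axis diastereomer is theasinensin E. The sensitive groups are the ten free phenols (two pyrogallols that autoxidise readily, two C-nucleophilic phloroglucinols) and the benzylic C2–O1 bond, which acid or base can open with loss of the C2 configuration. The main difficulty is congestion: both C2 centres sit directly beside the hindered axis, so every bond to C2 has to be made twice, in a crowded place, with control. The strategy rests on the C2–C3 unit, in which C2 carries O1 and C1' of ring B and C3 carries a hydroxyl and the C4 methylene bonded to C4a of ring A; this is the skeleton of L-tartaric acid with one carboxyl replaced by an aryl group and the other reduced to a benzylic CH2.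

## Retrosynthetic reasoning

**27 from 26.** The ten phenols are kept as benzyl ethers to the end. The last step cuts only O–benzyl bonds under neutral, reductive conditions, so the pyrogallols never meet base or oxidants.

**26 from 25 and 24.** The cis alcohol 26 is traced through ketone 25 to the trans alcohol 24. No skeletal bond is cut here; only C3 is re-set. The detour is accepted because the ring closure chosen below can deliver only the trans flavanol. In the forward direction the C2 aryl group must steer a bulky hydride to the opposite face of the C3 carbonyl.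

**24 from 23 and 21.** The O1–C2 bond of each pyran ring is cut. It is a benzylic C–O bond that can be formed by intramolecular displacement with inversion. Cutting it converts each heterocycle into an acyclic 1-aryl-1,2-diol with a 2-hydroxybenzyl group on C3, which is hexol 21. The forward reaction must activate only the benzylic oxygen. This is done through the cyclic orthoester 22, which ionises and is opened at C2 by the phenol, leaving a formate on O3 (23).

**21 from 20.** The diols and the two ring A phenols are masked as acetonides and methoxymethyl ethers. Both masks are acetals and fall in one acidic operation that leaves the benzyl ethers alone.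

**20 from 18 and 10 (key disconnection).** Both C2–C1' bonds are cut. This separates the molecule into a symmetric biaryl dihalide 18, which can be made and resolved before any carbon stereocentre exists, and two copies of the chiral-pool ester 10. A polar alternative at the same bond (aryl metal plus aldehyde) would give an uncontrolled carbinol centre. The radical route instead forms C2 inside a dioxolane whose neighbouring centre dictates the trans outcome. The forward reaction is a nickel-catalysed, cathodically driven decarboxylative arylation that has to run twice on one biaryl, through the mono-coupled iodide 19.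

**10 from 9, 8, 5 and 2.** The C4–C4a bond is cut between a primary electrophilic carbon (triflate 5) and a ring A nucleophile (aryllithium 6, then Grignard reagent 7, made from 2). Ring A is the cheapest part of the target and is bought rather than built. The ester of 8 is then hydrolysed to acid 9 and activated as the N-acyloxyphthalimide 10.

**5 from 4 and 3; 2 from 1.** The two ester groups of 3 are homotopic, so reduction of one gives a single hydroxy ester 4 with the future C3 centre intact. Ether 2 comes from phenol 1 by protection with the group that later directs the metalation.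

**18 from 17, 15, 14, 13, 12 and 11.** The biaryl bond is cut last, into two identical halves. Two molecules of the bromo iodide 12 (from 11) are joined at their iodinated carbons, because an aryl iodide next to a bromide couples through the iodide only. The bromines of 13 survive as placeholders through the exchange of methyl for benzyl ethers (14, 15) and are then swapped for iodine via 16. The racemic diiodide 17 is resolved to 18.

## Alternatives that were turned down

**Alternative 1:** The disconnection is C8–C8a in each ring A, so both phloroglucinol rings are built de novo. In the forward key step an alkoxide base opens both 4-hydroxy-6-methyl-2-pyrone rings of the bis-pyrone A1 at the lactone carbonyl. In each opened chain the terminal methyl carbanion then closes onto the ester carbon, and aromatisation gives the bis(2-alkylphloroglucinol) A2.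
- In its favour: A2 already has the erythro C2/C3 pattern (silyloxy on C2, benzyloxy on C3), so an invertive closure at C2 would give the cis flavanol directly. On this point it is stronger than the chosen route, which needs an oxidation and a reduction to correct C3.
- Against it: ring A is the one part of the target that can be bought (compound 1), so building it spends the key step on the easiest ring. The Claisen-type closure needs the least acidic position of an already multiply deprotonated chain to attack, twice, on a large polyether, and relactonisation or fragmentation of the opened chain competes. A2 then carries six free phloroglucinol hydroxyls that must be handled or re-protected. A1 itself still needs the biaryl and four stereocentres from separate chemistry, so no steps are saved.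
- The chosen strategy instead puts its key step on the hardest bond, C2–C1', and sets C2 there.

**Alternative 2:** The disconnection is C1'–C2' and C5'–C6' in each ring B. In the forward key step the tetrakis(benzyloxy)-2,2'-bifuran A3 acts twice as a diene toward the chiral ynone A4. Acid-induced opening of both oxygen bridges then aromatises the new rings to the biaryl bis(aryl ketone) A5, with the furan oxygen as the C5' hydroxyl.
- In its favour: the hindered biaryl bond is already present as the easily made bifuran bond, so no Ullmann coupling and no halogen exchange are needed. Here it is stronger than the chosen route, which spends six steps on 18.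
- Against it: the cycloaddition must occur at the furan carbon that carries the other furan, and furan Diels–Alder adducts revert easily. Both the cycloaddition regiochemistry and the direction of bridge opening must go one way, twice. The axis forms without control when the bridgeheads become sp2 carbons. The α-benzyloxy ketone centre of A5 can epimerise under the aromatising acid. C2 arrives as a ketone, so a diastereoselective reduction beside the axis, a differentiation of the free C5' hydroxyl and the ring closure all remain.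
- The chosen strategy buys both aromatic rings, fixes the axis by resolution, and forms C2 as a stereocentre in the bond-forming step.

**Alternative 3:** The disconnection is O1–C2 and C3–C4 in both pyran rings. In the forward key step the hydroxymethylphenol A6 loses water to the o-quinone methide A7. Two molecules of A7 add across the two (Z)-vinylsilane arms of the biaryl A8, giving the bis(3-silyl) flavan A9. Oxidation of the C–Si bonds with retention would follow.
- In its favour: it is the most convergent and the shortest of the four routes. Both heterocycles and the cis relationship (from the Z geometry) arise in one operation. On step economy it is clearly stronger than the chosen route.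
- Against it: nothing but the remote axis controls the absolute configuration of the four new centres, so up to three diastereomeric products are possible and the facial preference cannot be predicted from the structure. A β-silylstyrene is only a moderate partner for an electron-poor heterodiene. A stepwise zwitterionic pathway or Z-to-E isomerisation would erode the cis relationship. Two hindered secondary C–Si bonds must then be oxidised beside ten benzyl ethers.
- The chosen strategy is longer but takes its stereocontrol from a chiral-pool centre directly adjacent to the reacting carbon.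

Key step: step 13

## Route

Step 1
Reactants: 1 3,5-bis(benzyloxy)phenol
Product: 2 1,3-bis(benzyloxy)-5-(methoxymethoxy)benzene
Conditions: MOMCl, i-Pr2NEt, CH2Cl2, 0 °C to rt
Reagents that add atoms: chloromethyl methyl ether, COCCl
Why: O-alkylation of the phenol with a reactive α-chloro ether; the methoxymethyl ether later directs ortho-lithiation and is the one ring A mask that acid removes while the benzyl ethers stay.

Step 2
Reactants: 3 dimethyl (4R,5R)-2,2-dimethyl-1,3-dioxolane-4,5-dicarboxylate
Product: 4 methyl (4R,5S)-5-(hydroxymethyl)-2,2-dimethyl-1,3-dioxolane-4-carboxylate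
Conditions: NaBH4 (0.55 equiv), MeOH, 0 °C to rt
Reagents that add atoms: none
Why: Borohydride reduction of an α-alkoxy-activated ester; the two esters of 3 are homotopic, so monoreduction gives a single hydroxy ester, the future C3 centre is untouched, and unreacted 3 is recovered.

Step 3
Reactants: 4 methyl (4R,5S)-5-(hydroxymethyl)-2,2-dimethyl-1,3-dioxolane-4-carboxylate
Product: 5 methyl (4R,5S)-2,2-dimethyl-5-{[(trifluoromethylsulfonyl)oxy]methyl}-1,3-dioxolane-4-carboxylate
Conditions: Tf2O, 2,6-lutidine, CH2Cl2, -78 to -30 °C; used crude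
Reagents that add atoms: trifluoromethanesulfonic anhydride, O=S(=O)(OS(=O)(=O)C(F)(F)F)C(F)(F)F
Why: O-sulfonylation of a primary alcohol; the triflate is needed because substitution next to a dioxolane oxygen is slow with weaker leaving groups.

Step 4
Reactants: 2 1,3-bis(benzyloxy)-5-(methoxymethoxy)benzene, 5 methyl (4R,5S)-2,2-dimethyl-5-{[(trifluoromethylsulfonyl)oxy]methyl}-1,3-dioxolane-4-carboxylate
Product: 8 methyl (4R,5S)-5-[4,6-bis(benzyloxy)-2-(methoxymethoxy)benzyl]-2,2-dimethyl-1,3-dioxolane-4-carboxylate, via aryllithium 6 (not isolated), via arylmagnesium bromide 7 (not isolated)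
Conditions: 2, n-BuLi, THF, 0 °C; MgBr2·OEt2, 0 °C; CuBr·SMe2 (10 mol%), then 5, -40 to -10 °C
Reagents that add atoms: none
Why: Directed ortho-metalation at the carbon between the methoxymethoxy and a benzyloxy group, transmetalation to magnesium, and copper-catalysed SN2 alkylation by the primary triflate form the C4–C4a bond; the hindered aryl nucleophile should displace the triflate much faster than it adds to the ester at low temperature, and no stereocentre is involved.

Step 5
Reactants: 8 methyl (4R,5S)-5-[4,6-bis(benzyloxy)-2-(methoxymethoxy)benzyl]-2,2-dimethyl-1,3-dioxolane-4-carboxylate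
Product: 9 (4R,5S)-5-[4,6-bis(benzyloxy)-2-(methoxymethoxy)benzyl]-2,2-dimethyl-1,3-dioxolane-4-carboxylic acid
Conditions: LiOH·H2O, THF/MeOH/H2O, 0 °C to rt; then 1 M HCl to pH 3–4 at 0 °C
Reagents that add atoms: lithium hydroxide, [Li+].[OH-]
Why: Saponification of a methyl ester; any epimerisation next to the carboxylate is harmless because this carbon becomes a planar radical in step 13, and the brief cold acidification spares both acetals.

Step 6
Reactants: 9 (4R,5S)-5-[4,6-bis(benzyloxy)-2-(methoxymethoxy)benzyl]-2,2-dimethyl-1,3-dioxolane-4-carboxylic acid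
Product: 10 1,3-dioxoisoindolin-2-yl (4R,5S)-5-[4,6-bis(benzyloxy)-2-(methoxymethoxy)benzyl]-2,2-dimethyl-1,3-dioxolane-4-carboxylate
Conditions: N-hydroxyphthalimide, N,N'-diisopropylcarbodiimide, DMAP (cat.), CH2Cl2, rt
Reagents that add atoms: N-hydroxyphthalimide, ON1C(=O)c2ccccc2C1=O
Why: Carbodiimide esterification (Steglich type) gives the redox-active ester; it is filtered through silica and used promptly because esters of α-alkoxy acids hydrolyse easily.

Step 7
Reactants: 11 5-bromo-1,2,3-trimethoxybenzene
Product: 12 1-bromo-2-iodo-3,4,5-trimethoxybenzene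
Conditions: N-iodosuccinimide (1.05 equiv), CF3CO2H (cat.), MeCN, rt to 50 °C
Reagents that add atoms: N-iodosuccinimide, O=C1CCC(=O)N1I
Why: Electrophilic aromatic iodination; the two free positions are equivalent, each ortho to one methoxy group and para to another, so a single monoiodide is expected.

Step 8
Reactants: 12 1-bromo-2-iodo-3,4,5-trimethoxybenzene
Product: 13 racemic 2,2'-dibromo-4,4',5,5',6,6'-hexamethoxybiphenyl
Conditions: 12 (two molecules per biaryl), activated Cu bronze (excess), neat, 230 °C
Reagents that add atoms: second molecule of aryl iodide 12, COc1cc(Br)c(I)c(OC)c1OC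
Why: Ullmann reductive homocoupling, in which two molecules of 12 are joined at their iodinated carbons and both iodine atoms leave as CuI. Copper inserts into the C–I bond far faster than into C–Br, so the biaryl bond forms at the iodinated carbon and both bromines remain ortho to it.

Step 9
Reactants: 13 racemic 2,2'-dibromo-4,4',5,5',6,6'-hexamethoxybiphenyl
Product: 14 racemic 2,2'-dibromobiphenyl-4,4',5,5',6,6'-hexol
Conditions: BBr3, CH2Cl2, -78 °C to rt; MeOH then H2O; argon
Reagents that add atoms: none
Why: Lewis-acid cleavage of aryl methyl ethers; the bromides are kept at this stage because they resist the protodehalogenation that an iodide para to a free hydroxyl would suffer in the HBr formed.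

Step 10
Reactants: 14 racemic 2,2'-dibromobiphenyl-4,4',5,5',6,6'-hexol
Product: 15 racemic 2,2'-dibromo-4,4',5,5',6,6'-hexakis(benzyloxy)biphenyl
Conditions: BnBr, K2CO3, DMF (degassed), 60 °C
Reagents that add atoms: benzyl bromide, BrCc1ccccc1
Why: Williamson etherification of all six phenols under exclusion of air installs the masks that are removed by hydrogenolysis at the end.

Step 11
Reactants: 15 racemic 2,2'-dibromo-4,4',5,5',6,6'-hexakis(benzyloxy)biphenyl
Product: 17 racemic 2,2'-diiodo-4,4',5,5',6,6'-hexakis(benzyloxy)biphenyl, via dilithiobiaryl 16 (not isolated)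
Conditions: n-BuLi (2.2 equiv), THF, -78 °C; I2, -78 °C to rt
Reagents that add atoms: iodine, II
Why: Double bromine–lithium exchange followed by iodinolysis; at -78 °C the exchange is much faster than benzylic deprotonation, and the lithiated carbons are not next to a benzyloxy group.

Step 12
Reactants: 17 racemic 2,2'-diiodo-4,4',5,5',6,6'-hexakis(benzyloxy)biphenyl
Product: 18 (aR)-2,2'-diiodo-4,4',5,5',6,6'-hexakis(benzyloxy)biphenyl
Conditions: preparative HPLC on cellulose tris(3,5-dimethylphenylcarbamate), hexane/i-PrOH; axis assigned by X-ray anomalous dispersion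
Reagents that add atoms: none
Why: Resolution of a tetra-ortho-substituted biaryl whose rotation barrier is high enough for the enantiomers to be stable; the iodine atoms allow direct assignment, and the (aR) descriptor returns unchanged once iodine has been replaced by carbon on both rings.

Step 13
Reactants: 18 (aR)-2,2'-diiodo-4,4',5,5',6,6'-hexakis(benzyloxy)biphenyl, 10 1,3-dioxoisoindolin-2-yl (4R,5S)-5-[4,6-bis(benzyloxy)-2-(methoxymethoxy)benzyl]-2,2-dimethyl-1,3-dioxolane-4-carboxylate
Product: 20 (aR)-4,4',5,5',6,6'-hexakis(benzyloxy)-2,2'-bis{(4S,5S)-5-[4,6-bis(benzyloxy)-2-(methoxymethoxy)benzyl]-2,2-dimethyl-1,3-dioxolan-4-yl}biphenyl, via mono-coupled iodide 19 (not isolated)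
Conditions: 10 (3 equiv), NiCl2(dme) (40 mol%), 2,2'-bipyridine (40 mol%), AgNO3 (30 mol%), LiCl, DMF, Mg anode, carbon-foam cathode, constant current, rt
Reagents that add atoms: none
Why: Low-valent nickel formed at the cathode inserts into a C–I bond of 18, while single-electron reduction of 10 expels phthalimide anion and CO2 and leaves a 2,2-dimethyl-1,3-dioxolan-4-yl radical; the divalent arylnickel captures this radical and the resulting trivalent alkyl(aryl)nickel reductively eliminates the C2–C1' bond, after which the cycle repeats on the second iodide of 19 with a second molecule of 10. The closest known reaction type is the nickel-electrocatalytic decarboxylative arylation of redox-active esters of α-alkoxy acids, tartrate-derived dioxolanes included, with aryl iodides. No ring is closed. The new stereocentre of each half (C2, dioxolane C4) is controlled by the neighbouring C5 centre that comes from 3: the planar α-oxy radical is arylated on the face anti to the C5 benzyl group, so the trans (4S,5S) dioxolane should form whatever the C4 configuration of 10. The step needs chemoselectivity between the partners, which is secured because only 18 carries carbon–halogen bonds and ring A and all ethers are inert at the potential used. Ester 10 is used in excess to offset radical dimerisation and reduction. The axis should be untouched because both ortho positions of the biaryl bond stay substituted throughout.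

Step 14
Reactants: 20 (aR)-4,4',5,5',6,6'-hexakis(benzyloxy)-2,2'-bis{(4S,5S)-5-[4,6-bis(benzyloxy)-2-(methoxymethoxy)benzyl]-2,2-dimethyl-1,3-dioxolan-4-yl}biphenyl
Product: 21 (aR)-4,4',5,5',6,6'-hexakis(benzyloxy)-2,2'-bis{(1S,2S)-3-[4,6-bis(benzyloxy)-2-hydroxyphenyl]-1,2-dihydroxypropyl}biphenyl
Conditions: conc. HCl (cat.), MeOH/THF, 40 °C
Reagents that add atoms: none
Why: Acid-catalysed acetal exchange with methanol removes both acetonides and both aryl methoxymethyl ethers; the benzylic C–O bond should hold under these mild conditions because its cation is destabilised by the vicinal hydroxyl and by the twisted, crowded ring B.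

Step 15
Reactants: 21 (aR)-4,4',5,5',6,6'-hexakis(benzyloxy)-2,2'-bis{(1S,2S)-3-[4,6-bis(benzyloxy)-2-hydroxyphenyl]-1,2-dihydroxypropyl}biphenyl
Product: 23 (aR)-4,4',5,5',6,6'-hexakis(benzyloxy)-2,2'-bis[(2R,3S)-5,7-bis(benzyloxy)-3-(formyloxy)chroman-2-yl]biphenyl, via bis-orthoester 22 (not isolated)
Conditions: HC(OEt)3, pyridinium p-toluenesulfonate (cat.), ClCH2CH2Cl, rt then 60 °C
Reagents that add atoms: triethyl orthoformate, CCOC(OCC)OCC
Why: Each diol forms a cyclic orthoformate that ionises to a dioxolanylium ion, and the ring A phenol opens it at the benzylic carbon in a 6-exo-tet SN2-type displacement; C2 is inverted (S to R), C3 is untouched, and the 2,3-trans flavan with a formate on O3 results.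

Step 16
Reactants: 23 (aR)-4,4',5,5',6,6'-hexakis(benzyloxy)-2,2'-bis[(2R,3S)-5,7-bis(benzyloxy)-3-(formyloxy)chroman-2-yl]biphenyl
Product: 24 (aR)-4,4',5,5',6,6'-hexakis(benzyloxy)-2,2'-bis[(2R,3S)-5,7-bis(benzyloxy)-3-hydroxychroman-2-yl]biphenyl
Conditions: K2CO3 (cat.), MeOH/THF, rt
Reagents that add atoms: none
Why: Base-catalysed transesterification removes the formates under conditions too mild to open the pyran ring.

Step 17
Reactants: 24 (aR)-4,4',5,5',6,6'-hexakis(benzyloxy)-2,2'-bis[(2R,3S)-5,7-bis(benzyloxy)-3-hydroxychroman-2-yl]biphenyl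
Product: 25 (aR)-4,4',5,5',6,6'-hexakis(benzyloxy)-2,2'-bis[(2R)-5,7-bis(benzyloxy)-3-oxochroman-2-yl]biphenyl
Conditions: Dess–Martin periodinane, CH2Cl2, rt; used at once
Reagents that add atoms: none
Why: Dess–Martin oxidation of the secondary alcohols under neutral, non-enolising conditions, so that the C2 centre next to the new ketone should keep its configuration.

Step 18
Reactants: 25 (aR)-4,4',5,5',6,6'-hexakis(benzyloxy)-2,2'-bis[(2R)-5,7-bis(benzyloxy)-3-oxochroman-2-yl]biphenyl
Product: 26 (aR)-4,4',5,5',6,6'-hexakis(benzyloxy)-2,2'-bis[(2R,3R)-5,7-bis(benzyloxy)-3-hydroxychroman-2-yl]biphenyl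
Conditions: LiBH(s-Bu)3, THF, -78 °C; then H2O
Reagents that add atoms: none
Why: Substrate-controlled ketone reduction; the bulky hydride approaches the flavan-3-one from the face opposite the C2 aryl group, placing the new hydroxyl cis to it (3R).

Step 19
Reactants: 26 (aR)-4,4',5,5',6,6'-hexakis(benzyloxy)-2,2'-bis[(2R,3R)-5,7-bis(benzyloxy)-3-hydroxychroman-2-yl]biphenyl
Product: 27 theasinensin C
Conditions: H2 (1 atm), Pd(OH)2/C, THF/MeOH, rt; filtration and evaporation under argon
Reagents that add atoms: none
Why: Hydrogenolysis of the ten benzyl ethers under neutral conditions frees the phenols without base or oxidant, and no stereocentre is affected.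

## Compound list

1 | 3,5-bis(benzyloxy)phenol | Oc1cc(OCc2ccccc2)cc(OCc2ccccc2)c1 | starting material
2 | 1,3-bis(benzyloxy)-5-(methoxymethoxy)benzene | COCOc1cc(OCc2ccccc2)cc(OCc2ccccc2)c1 | intermediate
3 | dimethyl (4R,5R)-2,2-dimethyl-1,3-dioxolane-4,5-dicarboxylate (dimethyl 2,3-O-isopropylidene-L-tartrate) | COC(=O)[C@@H]1OC(C)(C)O[C@H]1C(=O)OC | starting material
4 | methyl (4R,5S)-5-(hydroxymethyl)-2,2-dimethyl-1,3-dioxolane-4-carboxylate | COC(=O)[C@@H]1OC(C)(C)O[C@H]1CO | intermediate
5 | methyl (4R,5S)-2,2-dimethyl-5-{[(trifluoromethylsulfonyl)oxy]methyl}-1,3-dioxolane-4-carboxylate | COC(=O)[C@@H]1OC(C)(C)O[C@H]1COS(=O)(=O)C(F)(F)F | intermediate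
6 | [4,6-bis(benzyloxy)-2-(methoxymethoxy)phenyl]lithium | [Li]c1c(OCOC)cc(OCc2ccccc2)cc1OCc1ccccc1 | intermediate
7 | [4,6-bis(benzyloxy)-2-(methoxymethoxy)phenyl]magnesium bromide | Br[Mg]c1c(OCOC)cc(OCc2ccccc2)cc1OCc1ccccc1 | intermediate
8 | methyl (4R,5S)-5-[4,6-bis(benzyloxy)-2-(methoxymethoxy)benzyl]-2,2-dimethyl-1,3-dioxolane-4-carboxylate | COC(=O)[C@@H]1OC(C)(C)O[C@H]1Cc1c(OCOC)cc(OCc2ccccc2)cc1OCc1ccccc1 | intermediate
9 | (4R,5S)-5-[4,6-bis(benzyloxy)-2-(methoxymethoxy)benzyl]-2,2-dimethyl-1,3-dioxolane-4-carboxylic acid | OC(=O)[C@@H]1OC(C)(C)O[C@H]1Cc1c(OCOC)cc(OCc2ccccc2)cc1OCc1ccccc1 | intermediate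
10 | 1,3-dioxoisoindolin-2-yl (4R,5S)-5-[4,6-bis(benzyloxy)-2-(methoxymethoxy)benzyl]-2,2-dimethyl-1,3-dioxolane-4-carboxylate | O=C(ON1C(=O)c2ccccc2C1=O)[C@@H]1OC(C)(C)O[C@H]1Cc1c(OCOC)cc(OCc2ccccc2)cc1OCc1ccccc1 | intermediate
11 | 5-bromo-1,2,3-trimethoxybenzene | COc1cc(Br)cc(OC)c1OC | starting material
12 | 1-bromo-2-iodo-3,4,5-trimethoxybenzene | COc1cc(Br)c(I)c(OC)c1OC | intermediate
13 | racemic 2,2'-dibromo-4,4',5,5',6,6'-hexamethoxybiphenyl | COc1cc(Br)c(-c2c(Br)cc(OC)c(OC)c2OC)c(OC)c1OC | intermediate
14 | racemic 2,2'-dibromobiphenyl-4,4',5,5',6,6'-hexol | Oc1cc(Br)c(-c2c(Br)cc(O)c(O)c2O)c(O)c1O | intermediate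
15 | racemic 2,2'-dibromo-4,4',5,5',6,6'-hexakis(benzyloxy)biphenyl | Brc1cc(OCc9ccccc9)c(OCc9ccccc9)c(OCc9ccccc9)c1-c1c(Br)cc(OCc9ccccc9)c(OCc9ccccc9)c1OCc9ccccc9 | intermediate
16 | racemic 2,2'-dilithio-4,4',5,5',6,6'-hexakis(benzyloxy)biphenyl | [Li]c1cc(OCc9ccccc9)c(OCc9ccccc9)c(OCc9ccccc9)c1-c1c([Li])cc(OCc9ccccc9)c(OCc9ccccc9)c1OCc9ccccc9 | intermediate
17 | racemic 2,2'-diiodo-4,4',5,5',6,6'-hexakis(benzyloxy)biphenyl | Ic1cc(OCc9ccccc9)c(OCc9ccccc9)c(OCc9ccccc9)c1-c1c(I)cc(OCc9ccccc9)c(OCc9ccccc9)c1OCc9ccccc9 | intermediate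
18 | (aR)-2,2'-diiodo-4,4',5,5',6,6'-hexakis(benzyloxy)biphenyl | Ic1cc(OCc9ccccc9)c(OCc9ccccc9)c(OCc9ccccc9)c1-c1c(I)cc(OCc9ccccc9)c(OCc9ccccc9)c1OCc9ccccc9 | intermediate
19 | 4,4',5,5',6,6'-hexakis(benzyloxy)-2-{(4S,5S)-5-[4,6-bis(benzyloxy)-2-(methoxymethoxy)benzyl]-2,2-dimethyl-1,3-dioxolan-4-yl}-2'-iodobiphenyl, axis twisted as in 18 and 20 (formal descriptor (aS)) | CC1(C)O[C@@H](c2cc(OCc9ccccc9)c(OCc9ccccc9)c(OCc9ccccc9)c2-c2c(I)cc(OCc9ccccc9)c(OCc9ccccc9)c2OCc9ccccc9)[C@H](Cc2c(OCOC)cc(OCc9ccccc9)cc2OCc9ccccc9)O1 | intermediate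
20 | (aR)-4,4',5,5',6,6'-hexakis(benzyloxy)-2,2'-bis{(4S,5S)-5-[4,6-bis(benzyloxy)-2-(methoxymethoxy)benzyl]-2,2-dimethyl-1,3-dioxolan-4-yl}biphenyl | CC1(C)O[C@@H](c2cc(OCc9ccccc9)c(OCc9ccccc9)c(OCc9ccccc9)c2-c2c([C@@H]3OC(C)(C)O[C@H]3Cc3c(OCOC)cc(OCc9ccccc9)cc3OCc9ccccc9)cc(OCc9ccccc9)c(OCc9ccccc9)c2OCc9ccccc9)[C@H](Cc2c(OCOC)cc(OCc9ccccc9)cc2OCc9ccccc9)O1 | intermediate
21 | (aR)-4,4',5,5',6,6'-hexakis(benzyloxy)-2,2'-bis{(1S,2S)-3-[4,6-bis(benzyloxy)-2-hydroxyphenyl]-1,2-dihydroxypropyl}biphenyl | O[C@@H](c2cc(OCc9ccccc9)c(OCc9ccccc9)c(OCc9ccccc9)c2-c2c([C@H](O)[C@@H](O)Cc3c(O)cc(OCc9ccccc9)cc3OCc9ccccc9)cc(OCc9ccccc9)c(OCc9ccccc9)c2OCc9ccccc9)[C@@H](O)Cc1c(O)cc(OCc9ccccc9)cc1OCc9ccccc9 | intermediate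
22 | (aR)-4,4',5,5',6,6'-hexakis(benzyloxy)-2,2'-bis{(4S,5S)-5-[4,6-bis(benzyloxy)-2-hydroxybenzyl]-2-ethoxy-1,3-dioxolan-4-yl}biphenyl (orthoester carbons unassigned) | CCOC1O[C@@H](c2cc(OCc9ccccc9)c(OCc9ccccc9)c(OCc9ccccc9)c2-c2c([C@@H]3OC(OCC)O[C@H]3Cc3c(O)cc(OCc9ccccc9)cc3OCc9ccccc9)cc(OCc9ccccc9)c(OCc9ccccc9)c2OCc9ccccc9)[C@H](Cc2c(O)cc(OCc9ccccc9)cc2OCc9ccccc9)O1 | intermediate
23 | (aR)-4,4',5,5',6,6'-hexakis(benzyloxy)-2,2'-bis[(2R,3S)-5,7-bis(benzyloxy)-3-(formyloxy)chroman-2-yl]biphenyl | c9ccccc9COc1cc(OCc9ccccc9)c2c(c1)O[C@H](c1cc(OCc9ccccc9)c(OCc9ccccc9)c(OCc9ccccc9)c1-c1c([C@H]3Oc4cc(OCc9ccccc9)cc(OCc9ccccc9)c4C[C@@H]3OC=O)cc(OCc9ccccc9)c(OCc9ccccc9)c1OCc9ccccc9)[C@@H](OC=O)C2 | intermediate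
24 | (aR)-4,4',5,5',6,6'-hexakis(benzyloxy)-2,2'-bis[(2R,3S)-5,7-bis(benzyloxy)-3-hydroxychroman-2-yl]biphenyl (2,3-trans in both halves) | c9ccccc9COc1cc(OCc9ccccc9)c2c(c1)O[C@H](c1cc(OCc9ccccc9)c(OCc9ccccc9)c(OCc9ccccc9)c1-c1c([C@H]3Oc4cc(OCc9ccccc9)cc(OCc9ccccc9)c4C[C@@H]3O)cc(OCc9ccccc9)c(OCc9ccccc9)c1OCc9ccccc9)[C@@H](O)C2 | intermediate
25 | (aR)-4,4',5,5',6,6'-hexakis(benzyloxy)-2,2'-bis[(2R)-5,7-bis(benzyloxy)-3-oxochroman-2-yl]biphenyl | c9ccccc9COc1cc(OCc9ccccc9)c2c(c1)O[C@H](c1cc(OCc9ccccc9)c(OCc9ccccc9)c(OCc9ccccc9)c1-c1c([C@H]3Oc4cc(OCc9ccccc9)cc(OCc9ccccc9)c4CC3=O)cc(OCc9ccccc9)c(OCc9ccccc9)c1OCc9ccccc9)C(=O)C2 | intermediate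
26 | (aR)-4,4',5,5',6,6'-hexakis(benzyloxy)-2,2'-bis[(2R,3R)-5,7-bis(benzyloxy)-3-hydroxychroman-2-yl]biphenyl (deca-O-benzyl theasinensin C) | c9ccccc9COc1cc(OCc9ccccc9)c2c(c1)O[C@H](c1cc(OCc9ccccc9)c(OCc9ccccc9)c(OCc9ccccc9)c1-c1c([C@H]3Oc4cc(OCc9ccccc9)cc(OCc9ccccc9)c4C[C@H]3O)cc(OCc9ccccc9)c(OCc9ccccc9)c1OCc9ccccc9)[C@H](O)C2 | intermediate
27 | theasinensin C, (aR) axis, (2R,3R) in both halves | Oc1cc(O)c2c(c1)O[C@H](c1cc(O)c(O)c(O)c1-c1c([C@H]3Oc4cc(O)cc(O)c4C[C@H]3O)cc(O)c(O)c1O)[C@H](O)C2 | target

## Step count and least certain steps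

Total step count: 19. Longest linear sequence: 13 steps (11 to 27 through steps 7–19). The tartrate branch (3 to 27) is 12 steps.

**Step 13 (key step).** Three things can go wrong. The arylnickel formed at one iodide may engage the neighbouring C–I bond across the axis and form a nickelacycle, which would cost iodine, flatten the biaryl and lose the axis. Radical capture at the ortho-aryl nickel centre may be slow, so that radical dimerisation, hydrogen abstraction and proto-deiodination take over. The reaction may also stall after the first coupling.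
Fallback: set out from 18 and 10 and reverse the role of the biaryl. Iodine–lithium exchange on 18 (n-BuLi, THF, -78 °C) and transmetalation with ZnCl2 give the (aR)-bis(chlorozinc) biaryl F1. F1 is coupled with 10 under NiCl2(dme) and 4,4'-di-tert-butyl-2,2'-bipyridine in THF/DMF at rt, a decarboxylative Negishi-type arylation of redox-active esters. The aryl group then enters by transmetalation, no low-valent nickel meets a C–I bond, and the same anti radical capture applies. The sequence returns to the route at 20.

**Step 4.** The likely failure is addition of the aryl organometallic to the activated methyl ester, or deprotonation next to it, competing with substitution of the triflate. Some lithiation between the two benzyloxy groups is also possible.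
Fallback: set out from 3 and remove the ester before the C–C bond is made. LiAlH4 reduction of 3 gives 2,3-O-isopropylidene-L-threitol F2. Mono-silylation (NaH, t-BuMe2SiCl) gives the mono-silyl ether F3, and Tf2O/2,6-lutidine gives the triflate F4. Alkylation of aryllithium 6 (from 2) with F4 at -78 °C gives the arylated silyl ether F5. Bu4NF gives the primary alcohol F6, which is oxidised with TEMPO (cat.)/PhI(OAc)2 in MeCN/H2O to the acid. The sequence returns to the route at 9.

**Step 14.** The likely failure is ionisation of the electron-rich benzylic C2–O bond under protic acid. This would cause solvolysis, epimerisation at C2 or an uncontrolled direct ring closure.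
Fallback: set out from 20 and unmask in two orthogonal stages. Me3SiOTf/2,2'-bipyridyl in MeCN at 0 °C, then water, cleaves only the aryl methoxymethyl ethers (through the aryl silyl ethers) while the benzylic oxygen is still locked in the dioxolane, giving the bis-phenol bis-acetonide F7. Aqueous acetic acid in THF at 45 °C, too weak to ionise the benzylic alcohol, then removes the acetonides. The sequence returns to the route at 21.

**Step 15.** The SN2-type closure takes place at a benzylic carbon directly beside the tetra-ortho-substituted axis. It may be slow enough for the dioxolanylium ion to open by ionisation, so that the invertive course is lost, or the closure may stop after one half.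
Fallback: set out from 21 and close both rings by intramolecular Mitsunobu etherification (PPh3, diisopropyl azodicarboxylate, THF, 0 °C). The phenol displaces the activated benzylic hydroxyl with inversion. Epoxide formation from the diol is the competing path. This fallback passes through no new compound (F0) and returns to the route at 24, skipping 22, 23 and step 16.

**Step 17.** Enolisation of the flavan-3-one toward C2 would scramble the C2 centre, and enolisation toward C4 invites air oxidation. Both are more likely on a substrate with two such ketones.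
Fallback: set out from 24 and invert C3 without passing through a ketone. Mitsunobu esterification (4-nitrobenzoic acid, PPh3, diisopropyl azodicarboxylate, toluene) gives the cis bis(4-nitrobenzoate) F8; elimination to the flavene is its competing path. Methanolysis (K2CO3, MeOH/THF) then frees the alcohols. The sequence returns to the route at 26, skipping 25 and step 18.

## Further compounds

F1 | step 13 | (aR)-[4,4',5,5',6,6'-hexakis(benzyloxy)biphenyl-2,2'-diyl]bis(chlorozinc) | Cl[Zn]c1cc(OCc9ccccc9)c(OCc9ccccc9)c(OCc9ccccc9)c1-c1c([Zn]Cl)cc(OCc9ccccc9)c(OCc9ccccc9)c1OCc9ccccc9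
F2 | step 4 | [(4S,5S)-2,2-dimethyl-1,3-dioxolane-4,5-diyl]dimethanol (2,3-O-isopropylidene-L-threitol) | OC[C@@H]1OC(C)(C)O[C@H]1CO
F3 | step 4 | [(4S,5S)-5-({[tert-butyl(dimethyl)silyl]oxy}methyl)-2,2-dimethyl-1,3-dioxolan-4-yl]methanol | CC(C)(C)[Si](C)(C)OC[C@@H]1OC(C)(C)O[C@H]1CO
F4 | step 4 | [(4S,5S)-5-({[tert-butyl(dimethyl)silyl]oxy}methyl)-2,2-dimethyl-1,3-dioxolan-4-yl]methyl trifluoromethanesulfonate | CC(C)(C)[Si](C)(C)OC[C@@H]1OC(C)(C)O[C@H]1COS(=O)(=O)C(F)(F)F
F5 | step 4 | tert-butyl({(4S,5S)-5-[4,6-bis(benzyloxy)-2-(methoxymethoxy)benzyl]-2,2-dimethyl-1,3-dioxolan-4-yl}methoxy)dimethylsilane | CC(C)(C)[Si](C)(C)OC[C@@H]1OC(C)(C)O[C@H]1Cc1c(OCOC)cc(OCc2ccccc2)cc1OCc1ccccc1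
F6 | step 4 | {(4S,5S)-5-[4,6-bis(benzyloxy)-2-(methoxymethoxy)benzyl]-2,2-dimethyl-1,3-dioxolan-4-yl}methanol | OC[C@@H]1OC(C)(C)O[C@H]1Cc1c(OCOC)cc(OCc2ccccc2)cc1OCc1ccccc1
F7 | step 14 | (aR)-4,4',5,5',6,6'-hexakis(benzyloxy)-2,2'-bis{(4S,5S)-5-[4,6-bis(benzyloxy)-2-hydroxybenzyl]-2,2-dimethyl-1,3-dioxolan-4-yl}biphenyl | CC1(C)O[C@@H](c2cc(OCc9ccccc9)c(OCc9ccccc9)c(OCc9ccccc9)c2-c2c([C@@H]3OC(C)(C)O[C@H]3Cc3c(O)cc(OCc9ccccc9)cc3OCc9ccccc9)cc(OCc9ccccc9)c(OCc9ccccc9)c2OCc9ccccc9)[C@H](Cc2c(O)cc(OCc9ccccc9)cc2OCc9ccccc9)O1
F0 | step 15 | none | none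
F8 | step 17 | (aR)-4,4',5,5',6,6'-hexakis(benzyloxy)-2,2'-bis[(2R,3R)-5,7-bis(benzyloxy)-3-(4-nitrobenzoyloxy)chroman-2-yl]biphenyl | c9ccccc9COc1cc(OCc9ccccc9)c2c(c1)O[C@H](c1cc(OCc9ccccc9)c(OCc9ccccc9)c(OCc9ccccc9)c1-c1c([C@H]3Oc4cc(OCc9ccccc9)cc(OCc9ccccc9)c4C[C@H]3OC(=O)c8ccc(cc8)[N+](=O)[O-])cc(OCc9ccccc9)c(OCc9ccccc9)c1OCc9ccccc9)[C@H](OC(=O)c8ccc(cc8)[N+](=O)[O-])C2
A1 | alternative 1 | biaryl bis[erythro-1-(tert-butyldimethylsilyloxy)-2-(benzyloxy)-3-(4-hydroxy-6-methyl-2-oxo-2H-pyran-3-yl)propyl] compound | CC(C)(C)[Si](C)(C)O[C@@H](c1cc(OCc9ccccc9)c(OCc9ccccc9)c(OCc9ccccc9)c1-c1c([C@H](O[Si](C)(C)C(C)(C)C)[C@H](OCc9ccccc9)Cc3c(O)cc(C)oc3=O)cc(OCc9ccccc9)c(OCc9ccccc9)c1OCc9ccccc9)[C@H](OCc9ccccc9)Cc1c(O)cc(C)oc1=O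
A2 | alternative 1 | biaryl bis[erythro-1-(tert-butyldimethylsilyloxy)-2-(benzyloxy)-3-(2,4,6-trihydroxyphenyl)propyl] compound | CC(C)(C)[Si](C)(C)O[C@@H](c1cc(OCc9ccccc9)c(OCc9ccccc9)c(OCc9ccccc9)c1-c1c([C@H](O[Si](C)(C)C(C)(C)C)[C@H](OCc9ccccc9)Cc3c(O)cc(O)cc3O)cc(OCc9ccccc9)c(OCc9ccccc9)c1OCc9ccccc9)[C@H](OCc9ccccc9)Cc1c(O)cc(O)cc1O
A3 | alternative 2 | 3,3',4,4'-tetrakis(benzyloxy)-2,2'-bifuran | c1oc(-c2occ(OCc9ccccc9)c2OCc9ccccc9)c(OCc9ccccc9)c1OCc9ccccc9
A4 | alternative 2 | (4R)-5-[2-(allyloxy)-4,6-bis(benzyloxy)phenyl]-4-(benzyloxy)pent-1-yn-3-one | C#CC(=O)[C@H](OCc9ccccc9)Cc1c(OCC=C)cc(OCc9ccccc9)cc1OCc9ccccc9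
A5 | alternative 2 | biaryl bis(aryl ketone) with both B rings formed, 5'-hydroxyl free, ketone carbon = C2 | O=C(c1cc(O)c(OCc9ccccc9)c(OCc9ccccc9)c1-c1c(C(=O)[C@H](OCc9ccccc9)Cc3c(OCC=C)cc(OCc9ccccc9)cc3OCc9ccccc9)cc(O)c(OCc9ccccc9)c1OCc9ccccc9)[C@H](OCc9ccccc9)Cc1c(OCC=C)cc(OCc9ccccc9)cc1OCc9ccccc9
A6 | alternative 3 | 3,5-bis(benzyloxy)-2-(hydroxymethyl)phenol | OCc1c(O)cc(OCc9ccccc9)cc1OCc9ccccc9
A7 | alternative 3 | 3,5-bis(benzyloxy)-6-methylidenecyclohexa-2,4-dien-1-one (o-quinone methide) | C=C1C(=O)C=C(OCc9ccccc9)C=C1OCc9ccccc9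
A8 | alternative 3 | 4,4',5,5',6,6'-hexakis(benzyloxy)-2,2'-bis[(Z)-2-(benzyldimethylsilyl)vinyl]biphenyl | c9ccccc9C[Si](C)(C)/C=C\c1cc(OCc9ccccc9)c(OCc9ccccc9)c(OCc9ccccc9)c1-c1c(/C=C\[Si](C)(C)Cc9ccccc9)cc(OCc9ccccc9)c(OCc9ccccc9)c1OCc9ccccc9
A9 | alternative 3 | deca-O-benzyl bis(3-deoxy-3-benzyldimethylsilyl) theasinensin C, 2,3-cis in both halves | c9ccccc9COc1cc(OCc9ccccc9)c2c(c1)O[C@H](c1cc(OCc9ccccc9)c(OCc9ccccc9)c(OCc9ccccc9)c1-c1c([C@H]3Oc4cc(OCc9ccccc9)cc(OCc9ccccc9)c4C[C@H]3[Si](C)(C)Cc9ccccc9)cc(OCc9ccccc9)c(OCc9ccccc9)c1OCc9ccccc9)[C@H]([Si](C)(C)Cc9ccccc9)C2
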